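## Retrosynthetic overview

1. Feature: each O–CH(CH3) carbon of the target spans one carbocycle. It joins the oxygen on one carbon of the central eight-membered ring to the ring carbon 1,4 to it across the C=C shared with that carbocycle. With both epoxycyclohexenone rings read as 1,4-dimethoxybenzenes, each pyran is an isochroman, and the core is a 5,6,11,12-tetrahydrodibenzo[a,e][8]annulene bridged C5–O–CH(CH3)–C12 and C6–O–CH(CH3)–C11.
2. Late stage: the C4/C7 carbinols come from hindrance-guided reduction of a bis(epoxyquinone), made by outer-face nucleophilic epoxidation of the bis-quinone, itself from oxidative demethylation of the tetramethoxy cage. The two C–CH3 bonds come from exo methyl transfer from AlMe3 to the CH oxocarbenium ions of a bis-lactol.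
3. Key disconnection: the C12–CH(OH) and C11–CH(OH) bonds of the bis-lactol. They arise by two-electron reduction of the C11=C12 stilbene bond of the trans-(5S,6S)-diformate and two O-to-C formyl transfers, which close both pyrans at once.
4. The diformate comes from the (5S,6S)-diol, made by desymmetrising hydrolysis of the meso mono-epoxide of tetramethoxydibenzocyclooctatetraene. That tetraene comes from a double Wittig reaction of a dialdehyde and a bis-phosphonium salt, both from 2,3-dimethylhydroquinone.
5. Ring order: arenes (bought) → eight-membered ring (step 5) → both pyrans (step 9) → quinones (step 12) → oxiranes (step 13).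

Key step: step 9

Assumption: the sense of induction of the chiral catalysts in steps 7 and 13 is carried over from the closest model substrates (cis-disubstituted meso-epoxides; quinones and quinone monoketals); if a catalyst favours the other sense, its antipode or pseudo-enantiomer is used and nothing else changes.

Descriptors:
- Locants are those of dibenzo[a,e][8]annulene. C5/C6 carry oxygen and C11/C12 carry carbon. C4 and C7 are peri to C5 and C6; C1 and C10 are peri to C12 and C11.
- exo = pointing away from the carbocycle of the other half; endo = pointing under it.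
- Outer face of a carbocycle = the face on the side of its own O–CH bridge; inner face = the face over which the bridge of the other half lies.

## Route

Step 1
Reactants: 1 2,3-dimethylbenzene-1,4-diol
Product: 2 1,4-dimethoxy-2,3-dimethylbenzene
Conditions: MeI (2.5 equiv), K2CO3, acetone, reflux, N2
Reagents that add atoms: iodomethane, CI
Why: Williamson ether synthesis: both phenoxides are methylated by SN2 attack on MeI, which masks the hydroquinone as the oxidatively cleavable dimethyl ether; no stereocentre is formed.

Step 2
Reactants: 2 1,4-dimethoxy-2,3-dimethylbenzene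
Product: 3 2,3-bis(bromomethyl)-1,4-dimethoxybenzene
Conditions: NBS (2.1 equiv), AIBN (cat.), PhCF3, reflux, visible light
Reagents that add atoms: N-bromosuccinimide, O=C1CCC(=O)N1Br
Why: Wohl–Ziegler bromination: in a non-polar medium under radical initiation each benzylic methyl group should be brominated once, faster than the ring is attacked.

Step 3
Reactants: 3 2,3-bis(bromomethyl)-1,4-dimethoxybenzene
Product: 4 3,6-dimethoxybenzene-1,2-dicarbaldehyde
Conditions: 4-methylmorpholine N-oxide (8 equiv), 4 Å molecular sieves, MeCN, rt
Reagents that add atoms: 4-methylmorpholine N-oxide, C[N+]1([O-])CCOCC1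
Why: Kornblum-type oxidation with an amine N-oxide: SN2 displacement of each bromide by the N-oxide oxygen and base-induced loss of 4-methylmorpholine give both aldehydes without over-oxidation.

Step 4
Reactants: 3 2,3-bis(bromomethyl)-1,4-dimethoxybenzene
Product: 5 [(3,6-dimethoxy-1,2-phenylene)bis(methylene)]bis(triphenylphosphonium) dibromide
Conditions: PPh3 (2.2 equiv), DMF, 110 °C
Reagents that add atoms: triphenylphosphine, c1ccc(cc1)P(c1ccccc1)c1ccccc1
Why: Quaternisation (SN2) of PPh3 by both benzylic bromides should give the crystalline Wittig salt.

Step 5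
Reactants: 4 3,6-dimethoxybenzene-1,2-dicarbaldehyde; 5 bis-phosphonium dibromide
Product: 7 (5Z,11Z)-1,4,7,10-tetramethoxydibenzo[a,e][8]annulene, via Z-stilbene aldehyde phosphonium bromide 6 (not isolated)
Conditions: LiOMe (2.2 equiv, in MeOH, syringe pump over 12 h), DMF, 90 °C, ca. 0.01 M
Reagents that add atoms: none
Why: Two-fold Wittig olefination under pseudo-high dilution: the semi-stabilised benzylide with ortho-alkoxy groups on both partners favours the Z-alkene 6, and the second, intramolecular olefination can close the eight-membered ring only as the Z,Z-diene.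

Step 6
Reactants: 7 (5Z,11Z)-1,4,7,10-tetramethoxydibenzo[a,e][8]annulene
Product: 8 meso-(5R,6S,11Z)-5,6-epoxy-1,4,7,10-tetramethoxy-5,6-dihydrodibenzo[a,e][8]annulene
Conditions: dimethyldioxirane (0.8 equiv, in acetone), CH2Cl2, −20 °C; unreacted 7 recycled
Reagents that add atoms: dimethyldioxirane, CC1(C)OO1
Why: Prilezhaev-type concerted syn oxygen transfer to one Z-alkene gives the cis, hence meso, oxirane; the deficit of oxidant limits double epoxidation and the neutral reagent spares the acid-labile, electron-rich benzylic epoxide.

Step 7
Reactants: 8 meso-epoxide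
Product: 9 (5S,6S,11Z)-1,4,7,10-tetramethoxy-5,6-dihydrodibenzo[a,e][8]annulene-5,6-diol
Conditions: cyclic oligomeric (R,R)-(salen)Co(OTs) (2 mol % Co), H2O (1.5 equiv), MeCN/CH2Cl2, 0 °C → rt
Reagents that add atoms: water, O
Why: Enantioselective desymmetrising hydrolysis of a meso-epoxide by cooperative trivalent-cobalt salen catalysis: one cobalt centre activates the oxirane and a second delivers hydroxide to one of the two enantiotopic benzylic carbons with inversion, so one centre is retained, the other inverted, and the trans-(5S,6S)-diol results.

Step 8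
Reactants: 9 (5S,6S)-diol; 10 formic acid
Product: 11 (5S,6S,11Z)-1,4,7,10-tetramethoxy-5,6-dihydrodibenzo[a,e][8]annulene-5,6-diyl diformate
Conditions: HCO2H/Ac2O (premixed, 50 °C, 2 h, then 0 °C), pyridine, CH2Cl2, 0 °C → rt
Reagents that add atoms: formic acid (10), OC=O
Why: O-Formylation through the mixed anhydride: each alcohol attacks the more electrophilic formyl carbonyl of acetic formic anhydride under basic conditions, so the benzylic C–O bonds and both stereocentres are untouched.

Step 9
Reactants: 11 (5S,6S)-diformate
Product: 14 (5S,6S,11S,12S)-1,4,7,10-tetramethoxy-5,6,11,12-tetrahydrodibenzo[a,e][8]annulene bridged C5–O–CH(OH)–C12 and C6–O–CH(OH)–C11 (bis-lactol cage; anomeric mixture; exo,exo anomer drawn), via 11,12-dilithio diformate 12 (not isolated), via dilithium bis-lactolate 13 (not isolated)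
Conditions: lithium 4,4'-di-tert-butylbiphenylide (0.4 M in THF, ca. 2.05 equiv, added dropwise to the first lasting green colour), THF (0.005 M in 11), −95 °C; then AcOH (2.2 equiv), −95 °C → rt
Reagents that add atoms: none
Why: Proposed new method: the arenide transfers two electrons to the cis-stilbene unit of 11, the lowest-lying π* system present, and turns C11=C12 into the vicinal dibenzylic dilithio species 12, whose central bond is then free to twist; C12 adds to the formyl carbon on O–C5 and C11 to that on O–C6, each across its own arene, and the acyl transfer halts at the tetrahedral stage because the alkoxide formed is already the lactolate 13, which AcOH protonates to 14. The closest known reaction types are the reductive vicinal double C-acylation and dicarboxylation of stilbenes and styrenes (alkali metal, Mg or cathode) and anionic O-to-C acyl or carbamoyl migrations onto benzylic carbanions (homo-Fries type); their intramolecular union on a formate ester has not been shown. Both pyrans close in the 6-exo-trig mode through six-membered, lithium-bridged transition states. C11 and C12 are set by C6 and C5: the one-atom tether lets each formyl carbon reach only the carbanion face on the side of its own C–O bond (1,4-cis across the arene), and since the two C–O bonds are trans the new bonds form on opposite faces of the eight-membered ring and give the C2 cage, whereas the lactol carbons are left uncontrolled (OH exo expected, as only H fits under the opposite arene, which is also why formate and not acetate is the migrating group) and are erased in step 11. The step needs electron uptake by the alkene rather than by the esters, and addition to C=O faster than loss of formate from the benzylic carbons (mesolytic cleavage or 1,4-elimination); the first is secured by the conjugated stilbene and by titrating the reductant at −95 °C, the second by the non-enolisable, highly electrophilic formyl group and by the peri-methoxy groups, which hold C5–H and C6–H in the arene planes and so keep both formates poised over C12 and C11.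

Step 10
Reactants: 14 bis-lactol cage
Product: 15 bis(anomeric acetate) of 14 (bridges C5–O–CH(OAc)–C12 and C6–O–CH(OAc)–C11; exo,exo anomer drawn)
Conditions: Ac2O, pyridine, DMAP (cat.), CH2Cl2, 0 °C → rt
Reagents that add atoms: acetic anhydride, CC(=O)OC(C)=O
Why: DMAP-catalysed anomeric O-acetylation turns both lactol hydroxyls into leaving groups; the ring-closed form is trapped because the cage holds O–C5 and O–C6 against the former formyl carbons, and the anomeric configuration is of no consequence.

Step 11
Reactants: 15 bis(anomeric acetate); 16 trimethylaluminium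
Product: 17 (5S,6S,11S,12S)-1,4,7,10-tetramethoxy cage bridged C5–O–CH(CH3)–C12 and C6–O–CH(CH3)–C11, both bridge carbons R, both methyl groups exo
Conditions: AlMe3 (6 equiv), CH2Cl2, −78 → 0 °C; aq. KNaC4H4O6
Reagents that add atoms: trimethylaluminium (16), C[Al](C)C
Why: Lewis-acid-mediated C-glycosidation-type methylation of lactol acetates: AlMe3 ionises each acetate to the CH oxocarbenium ion and transfers methyl to its exo face because the endo face lies under the arene of the other half, which sets both O–CH(CH3) centres as R (the reverse order, C-methyl oxocarbenium plus hydride, would put methyl endo and give the wrong epimer).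

Step 12
Reactants: 17 dimethyl tetramethoxy cage
Product: 18 cage bis-quinone (17 with both arenes as 1,4-benzoquinones; carbonyls at C1, C4, C7, C10)
Conditions: (NH4)2Ce(NO3)6 (5 equiv), MeCN/H2O 2:1, 0 °C
Reagents that add atoms: water, O
Why: Oxidative demethylation of 1,4-dimethoxyarenes to p-quinones, routine for isochromans: each arene gives up two electrons, takes up two molecules of water and releases two of methanol, while the cage ethers and all six stereocentres are left alone.

Step 13
Reactants: 18 cage bis-quinone
Product: 19 cage bis(epoxyquinone) (18 with cis-oxiranes at C2–C3 and C8–C9, both on the outer faces)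
Conditions: tBuOOH (5 equiv), 0.1 M aq. NaOH, N-benzylcinchonidinium chloride (20 mol %), toluene, 0 °C
Reagents that add atoms: tert-butyl hydroperoxide, CC(C)(C)OO
Why: Asymmetric Weitz–Scheffer epoxidation under chiral phase-transfer catalysis, known for 1,4-quinones and quinone monoketals: the peroxide anion adds only to the unsubstituted C2=C3 and C8=C9 bonds (the ring-fusion C=C is tetrasubstituted and buried), the outer face being slightly favoured by the substrate (the inner face carries the O–CH bridge of the other half) and selected by the ion-paired ammonium cation identically in both homotopic rings, while the bridgehead C–H bonds lie in the quinone planes and cannot be enolised by the base.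

Step 14
Reactants: 19 cage bis(epoxyquinone)
Product: 20 epoxytwinol A
Conditions: iBu2AlH (2.3 equiv), THF, −78 °C; aq. KNaC4H4O6
Reagents that add atoms: none
Why: Regio- and diastereoselective 1,2-reduction of an epoxyquinone with iBu2AlH, the reagent known to give anti-epoxy alcohols by coordination to the oxirane oxygen and hydride delivery from that face: C4=O and C7=O lie in the bay lined only by the two pyran oxygens, whereas C1=O and C10=O are shielded on the outer face by the exo methyl group and on the inner face by the endo C–H of the other bridge, so hydride enters C4 and C7 from the outer face and leaves both hydroxyls on the inner face, anti to the oxiranes.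

## Compound list

1 | 2,3-dimethylbenzene-1,4-diol | Cc1c(C)c(O)ccc1O | starting material
2 | 1,4-dimethoxy-2,3-dimethylbenzene | COc1ccc(OC)c(C)c1C | intermediate
3 | 2,3-bis(bromomethyl)-1,4-dimethoxybenzene | COc1ccc(OC)c(CBr)c1CBr | intermediate
4 | 3,6-dimethoxybenzene-1,2-dicarbaldehyde | COc1ccc(OC)c(C=O)c1C=O | intermediate
5 | [(3,6-dimethoxy-1,2-phenylene)bis(methylene)]bis(triphenylphosphonium) dibromide | COc1ccc(OC)c(C[P+](c2ccccc2)(c2ccccc2)c2ccccc2)c1C[P+](c1ccccc1)(c1ccccc1)c1ccccc1.[Br-].[Br-] | intermediate
6 | (Z)-{2-[2-(2-formyl-3,6-dimethoxyphenyl)ethenyl]-3,6-dimethoxybenzyl}triphenylphosphonium bromide | COc1ccc(OC)c(C=O)c1/C=C\c1c(OC)ccc(OC)c1C[P+](c1ccccc1)(c1ccccc1)c1ccccc1.[Br-] | intermediate (not isolated)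
7 | (5Z,11Z)-1,4,7,10-tetramethoxydibenzo[a,e][8]annulene | COc1ccc(OC)c2/C=C\c3c(OC)ccc(OC)c3/C=C\c12 | intermediate
8 | meso-(5R,6S,11Z)-5,6-epoxy-1,4,7,10-tetramethoxy-5,6-dihydrodibenzo[a,e][8]annulene | COc1ccc(OC)c2/C=C\c3c(OC)ccc(OC)c3[C@H]4O[C@H]4c12 | intermediate
9 | (5S,6S,11Z)-1,4,7,10-tetramethoxy-5,6-dihydrodibenzo[a,e][8]annulene-5,6-diol | O[C@H]1c2c(OC)ccc(OC)c2/C=C\c2c(OC)ccc(OC)c2[C@@H]1O | intermediate
10 | formic acid | OC=O | starting material
11 | (5S,6S,11Z)-1,4,7,10-tetramethoxy-5,6-dihydrodibenzo[a,e][8]annulene-5,6-diyl diformate | O=CO[C@H]1c2c(OC)ccc(OC)c2/C=C\c2c(OC)ccc(OC)c2[C@@H]1OC=O | intermediate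
12 | 11,12-dilithio derivative of 11 (vicinal dibenzylic dianion) | [Li+].[Li+].O=CO[C@H]1c2c(OC)ccc(OC)c2[CH-][CH-]c2c(OC)ccc(OC)c2[C@@H]1OC=O | intermediate (not isolated)
13 | dilithium bis-lactolate of 14 (exo,exo drawn) | [Li+].[Li+].[O-][C@H]1O[C@H]2c3c(c(OC)ccc3OC)[C@@H]1[C@H]1c3c(c(OC)ccc3OC)[C@@H]2O[C@@H]1[O-] | intermediate (not isolated)
14 | bis-lactol of the tetramethoxy dibenzo cage (anomeric mixture, exo,exo drawn) | O[C@H]1O[C@H]2c3c(c(OC)ccc3OC)[C@@H]1[C@H]1c3c(c(OC)ccc3OC)[C@@H]2O[C@@H]1O | intermediate
15 | bis(anomeric acetate) of 14 (exo,exo drawn) | CC(=O)O[C@H]1O[C@H]2c3c(c(OC)ccc3OC)[C@@H]1[C@H]1c3c(c(OC)ccc3OC)[C@@H]2O[C@@H]1OC(C)=O | intermediate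
16 | trimethylaluminium | C[Al](C)C | starting material
17 | exo,exo-dimethyl tetramethoxy dibenzo cage | C[C@H]1O[C@H]2c3c(c(OC)ccc3OC)[C@@H]1[C@H]1c3c(c(OC)ccc3OC)[C@@H]2O[C@@H]1C | intermediate
18 | cage bis-quinone | C[C@H]1O[C@H]2C3=C(C(=O)C=CC3=O)[C@@H]1[C@H]1C3=C(C(=O)C=CC3=O)[C@@H]2O[C@@H]1C | intermediate
19 | cage bis(epoxyquinone), oxiranes on the outer faces | C[C@H]1O[C@H]2C3=C(C(=O)[C@@H]4O[C@@H]4C3=O)[C@@H]1[C@H]1C3=C(C(=O)[C@H]4O[C@H]4C3=O)[C@@H]2O[C@@H]1C | intermediate
20 | epoxytwinol A | C[C@H]1O[C@H]2C3=C(C(=O)[C@@H]4O[C@@H]4[C@H]3O)[C@@H]1[C@H]1C3=C([C@H](O)[C@H]4O[C@H]4C3=O)[C@@H]2O[C@@H]1C | target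

## Step count and risks

Total step count: 14. Longest linear sequence: 13 (1 → 2 → 3 → 5 → 7 → 8 → 9 → 11 → 14 → 15 → 17 → 18 → 19 → 20; step 3 is the side branch).

**Step 9.** What may go wrong: after electron uptake, formate may be lost from the benzylic carbons (mesolytic C–O cleavage or 1,4-elimination, ending in reductive elimination of both esters) faster than the carbanions add to the formyl groups. A transiently ring-opened formyl group may also be over-reduced.

The fallback sets out from diol 9 and returns at bis-lactol 14. It brings the bridge carbon in as CO2 instead of as a migrating formyl group.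
- Diol 9 is closed with 2,2-dimethoxypropane and catalytic TsOH to the trans-fused acetonide F1, whose alkoxide-type leaving groups resist reductive cleavage.
- Electroreductive vicinal dicarboxylation of its stilbene bond (CO2 at 1 atm, Mg anode, Pt cathode, Bu4NBF4, DMF, 0 °C) is a known reaction of stilbenes and styrenes in which CO2 traps the radical anion at once. It gives the 11,12-dicarboxylic acid F2.
- Warming with TsOH in wet toluene removes the acetonide and lactonises each acid onto the oxygen across its arene. The enolisable benzylic α-centres drift to the only configuration that can close twice, giving the bis-lactone F3.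
- iBu2AlH (2.2 equiv, CH2Cl2, −78 °C) reduces F3 to 14.

**Step 13.** What may go wrong: facial selectivity may be poor, because the two faces of each quinone differ only through remote groups, and the uncatalysed interfacial epoxidation of so electrophilic an acceptor may outrun the ion-paired pathway.

The fallback sets out from 17 and returns at 20. It moves the epoxidation to the quinone monoketal stage.
- Anodic oxidation of 17 (Pt anode, KOH/MeOH, 0 °C) gives the bis(quinone bisketal) F4.
- Mild acid (aq. AcOH/THF, 0 °C) should hydrolyse the C4 and C7 ketals first, since their ionisation places charge on the alkyl-substituted ring carbon. This gives the bis(quinone monoketal) F5.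
- This much less electrophilic dienone is the substrate class on which chiral ammonium-salt epoxidation is best established. It is epoxidised (tBuOOH, aq. NaOH, N-benzylcinchonidinium chloride, toluene) to the bis(epoxy ketone ketal) F6.
- The single carbonyl left in each ring removes the regiochemical question. iBu2AlH (THF, −78 °C) gives the bis(anti-epoxy alcohol ketal) F7.
- Aqueous HF in MeCN hydrolyses the two ketals to 20.

**Step 7.** What may go wrong: the opening may be slow, because the backside of the oxirane points into the tub of the eight-membered ring. The electron-rich benzylic C–O bond may also ionise, with loss of enantio- and trans-selectivity or Meinwald-type rearrangement.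

The fallback sets out from 7 and returns at 9. It sets both carbinol centres by catalyst-controlled ketone reduction.
- Mono-dihydroxylation of 7 (OsO4 cat., 4-methylmorpholine N-oxide as the limiting reagent, acetone/H2O) gives the meso cis-diol F8.
- Swern oxidation gives the 5,6-dione F9.
- Asymmetric transfer hydrogenation with RuCl[(R,R)-TsDPEN](p-cymene) in HCO2H/Et3N, the reaction that converts benzils into C2-symmetric hydrobenzoins, reduces both aryl ketones with the same sense to the (5S,6S)-diol 9.

## Further compounds

F1 | step 9 | acetonide of (5S,6S)-diol 9 | CC1(C)O[C@H]2c3c(OC)ccc(OC)c3/C=C\c3c(OC)ccc(OC)c3[C@@H]2O1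
F2 | step 9 | acetonide 11,12-dicarboxylic acid (the C2 isomer that lactonises is drawn) | CC1(C)O[C@H]2c3c(OC)ccc(OC)c3[C@@H](C(=O)O)[C@H](C(=O)O)c3c(OC)ccc(OC)c3[C@@H]2O1
F3 | step 9 | bis-lactone of the tetramethoxy dibenzo cage | O=C1O[C@H]2c3c(c(OC)ccc3OC)[C@@H]1[C@H]1c3c(c(OC)ccc3OC)[C@@H]2OC1=O
F4 | step 13 | cage bis(quinone bisketal), dimethyl ketals at C1, C4, C7, C10 | C[C@H]1O[C@H]2C3=C(C(OC)(OC)C=CC3(OC)OC)[C@@H]1[C@H]1C3=C(C(OC)(OC)C=CC3(OC)OC)[C@@H]2O[C@@H]1C
F5 | step 13 | cage bis(quinone monoketal), carbonyls at C4 and C7, ketals at C1 and C10 | C[C@H]1O[C@H]2C3=C(C(OC)(OC)C=CC3=O)[C@@H]1[C@H]1C3=C(C(=O)C=CC3(OC)OC)[C@@H]2O[C@@H]1C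
F6 | step 13 | cage bis(epoxy ketone ketal), oxiranes on the outer faces | C[C@H]1O[C@H]2C3=C(C(OC)(OC)[C@@H]4O[C@@H]4C3=O)[C@@H]1[C@H]1C3=C(C(=O)[C@H]4O[C@H]4C3(OC)OC)[C@@H]2O[C@@H]1C
F7 | step 13 | cage bis(anti-epoxy alcohol ketal) | C[C@H]1O[C@H]2C3=C(C(OC)(OC)[C@@H]4O[C@@H]4[C@H]3O)[C@@H]1[C@H]1C3=C([C@H](O)[C@H]4O[C@H]4C3(OC)OC)[C@@H]2O[C@@H]1C
F8 | step 7 | meso-(5R,6S,11Z)-1,4,7,10-tetramethoxy-5,6-dihydrodibenzo[a,e][8]annulene-5,6-diol | O[C@H]1c2c(OC)ccc(OC)c2/C=C\c2c(OC)ccc(OC)c2[C@H]1O
F9 | step 7 | (11Z)-1,4,7,10-tetramethoxydibenzo[a,e][8]annulene-5,6-dione | O=C1c2c(OC)ccc(OC)c2/C=C\c2c(OC)ccc(OC)c2C1=O
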